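**Assumption:** commercial (R)-(−)-linalool (≥97% ee) is the source of C7; core atoms are numbered as in 2,6-dioxabicyclo[3.3.0]octan-3-one (C1 = methyl-bearing ring-fusion carbon, C5 = ring-fusion CH, C7 = side-chain carbon).

## Retrosynthetic overview

1. Target 30 ⇒ aldehyde 27 + diethyl cinnamylphosphonate 28 (Horner–Wadsworth–Emmons, last step, so the diene never meets ozone, peroxide or H2).
2. Bicyclic core 25 ⇒ hydroxy butenolide 24 (oxa-Michael; THF ring formed second) ⇒ β-hydroxy lactone 22 (lactone ring formed first) ⇒ aldol adduct 20.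
3. Key C–C bond (C4–C5): intermolecular aldol addition of the lithium enolate of ethyl acetate 18 to the non-enolisable α-silyloxy aldehyde 17.
4. 17 ⇒ allylic alcohol 13 (C1 carbinol by Sharpless epoxidation, then hydride opening) ⇒ aldehyde 11 (α-methylenation with formaldehyde).
5. 11 ⇒ (R)-linalool 1: C7 from the chiral pool, vinyl group → side chain (hydroboration, Cu-catalysed Grignard coupling with 7), prenyl alkene → aldehyde (ozonolysis).

## Route

Step 1
Reactants: 1 (R)-(−)-linalool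
Product: 2 triethyl{[(3R)-3,7-dimethylocta-1,6-dien-3-yl]oxy}silane
Conditions: TESOTf, 2,6-lutidine, CH2Cl2, −78 → 0 °C
Reagents that add atoms: triethylsilyl trifluoromethanesulfonate, CC[Si](CC)(CC)OS(=O)(=O)C(F)(F)F
Why: Silyl triflate silylation masks the hindered tertiary allylic alcohol; the chiral-pool stereocentre (future C7) is not touched.

Step 2
Reactants: 2 triethyl{[(3R)-3,7-dimethylocta-1,6-dien-3-yl]oxy}silane
Product: 4 (3R)-3,7-dimethyl-3-(triethylsilyloxy)oct-6-en-1-ol, via B-alkyl-9-BBN borane 3 (not isolated)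
Conditions: 9-BBN, THF, 0 °C → rt; then 3 M NaOH, 30% H2O2, 0 °C → rt
Reagents that add atoms: hydrogen peroxide, OO
Why: Brown hydroboration–oxidation with bulky 9-BBN attacks only the monosubstituted vinyl group (boron on the terminal carbon) and leaves the trisubstituted alkene; the carbinol centre is not involved (3 is labelled S by CIP priorities only).

Step 3
Reactants: 4 (3R)-3,7-dimethyl-3-(triethylsilyloxy)oct-6-en-1-ol
Product: 5 (3R)-3,7-dimethyl-3-(triethylsilyloxy)oct-6-en-1-yl 4-methylbenzenesulfonate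
Conditions: TsCl, Et3N, DMAP (cat.), CH2Cl2, 0 °C → rt
Reagents that add atoms: p-toluenesulfonyl chloride, Cc1ccc(cc1)S(Cl)(=O)=O
Why: Sulfonylation of the only free (primary) alcohol provides the leaving group for sp3–sp3 coupling.

Step 4
Reactants: 6 7-bromoheptan-1-ol
Product: 7 benzyl 7-bromoheptyl ether
Conditions: BnOC(=NH)CCl3, TfOH (cat.), CH2Cl2/cyclohexane, rt
Reagents that add atoms: benzyl 2,2,2-trichloroacetimidate, N=C(OCc1ccccc1)C(Cl)(Cl)Cl
Why: Acid-catalysed imidate benzylation protects the alcohol without touching the alkyl bromide.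

Step 5
Reactants: 5 (3R)-3,7-dimethyl-3-(triethylsilyloxy)oct-6-en-1-yl 4-methylbenzenesulfonate; 7 benzyl 7-bromoheptyl ether
Product: 9 {[(6S)-15-(benzyloxy)-2,6-dimethylpentadec-2-en-6-yl]oxy}triethylsilane, via Grignard reagent 8 (not isolated)
Conditions: 7, Mg, THF, rt; then 5, Li2CuCl4 (5 mol %), THF, −30 °C → rt
Reagents that add atoms: none
Why: Kochi–Schlosser copper-catalysed coupling of a primary alkyl Grignard with a primary tosylate builds the nine-carbon tether; the stereocentre is untouched (label becomes S by CIP priorities only).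

Step 6
Reactants: 9 {[(6S)-15-(benzyloxy)-2,6-dimethylpentadec-2-en-6-yl]oxy}triethylsilane
Product: 11 (4S)-13-(benzyloxy)-4-methyl-4-(triethylsilyloxy)tridecanal, via ozonide 10 (not isolated)
Conditions: O3, CH2Cl2, −78 °C (Sudan Red end point); then PPh3, −78 °C → rt
Reagents that add atoms: ozone, [O-][O+]=O
Why: Ozonolysis with reductive work-up cleaves the only C=C bond (the electron-rich trisubstituted alkene reacts far faster than the benzyl ether) to give the aldehyde.

Step 7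
Reactants: 11 (4S)-13-(benzyloxy)-4-methyl-4-(triethylsilyloxy)tridecanal
Product: 12 (4S)-13-(benzyloxy)-4-methyl-2-methylidene-4-(triethylsilyloxy)tridecanal
Conditions: 37% aq. HCHO, pyrrolidine (10 mol %), EtCO2H (10 mol %), i-PrOH, 45 °C
Reagents that add atoms: formaldehyde, C=O
Why: Amine-catalysed Mannich-type condensation with formaldehyde (enamine attack on the iminium, then β-elimination) methylenates the only α-CH2 of the aldehyde.

Step 8
Reactants: 12 (4S)-13-(benzyloxy)-4-methyl-2-methylidene-4-(triethylsilyloxy)tridecanal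
Product: 13 (4S)-13-(benzyloxy)-4-methyl-2-methylidene-4-(triethylsilyloxy)tridecan-1-ol
Conditions: DIBAL-H, CH2Cl2, −78 °C; Rochelle salt work-up
Reagents that add atoms: none
Why: Clean 1,2-reduction of the enal gives the 2-substituted allylic alcohol required for directed epoxidation.

Step 9
Reactants: 13 (4S)-13-(benzyloxy)-4-methyl-2-methylidene-4-(triethylsilyloxy)tridecan-1-ol
Product: 14 [(2S)-2-[(2S)-11-(benzyloxy)-2-methyl-2-(triethylsilyloxy)undecyl]oxiran-2-yl]methanol
Conditions: Ti(OiPr)4 (10 mol %), L-(+)-DIPT (13 mol %), t-BuOOH (decane), 4 Å MS, CH2Cl2, −20 °C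
Reagents that add atoms: tert-butyl hydroperoxide, CC(C)(C)OO
Why: Sharpless asymmetric epoxidation delivers oxygen to one face of the 1,1-disubstituted allylic alkene under reagent control (same sense as methallyl alcohol → (S)-2-methylglycidol with L-(+)-tartrate), setting the future C1 centre.

Step 10
Reactants: 14 [(2S)-2-[(2S)-11-(benzyloxy)-2-methyl-2-(triethylsilyloxy)undecyl]oxiran-2-yl]methanol
Product: 15 (2S,4S)-13-(benzyloxy)-2,4-dimethyl-4-(triethylsilyloxy)tridecane-1,2-diol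
Conditions: LiAlH4, THF, 0 °C → rt
Reagents that add atoms: none
Why: SN2 hydride opening at the unsubstituted epoxide CH2 turns it into the C1 methyl group and leaves the tertiary C–O bond, and hence the configuration, intact.

Step 11
Reactants: 15 (2S,4S)-13-(benzyloxy)-2,4-dimethyl-4-(triethylsilyloxy)tridecane-1,2-diol
Product: 16 (2S,4S)-13-(benzyloxy)-2,4-dimethyl-1,2,4-tris(triethylsilyloxy)tridecane
Conditions: TESOTf (2.6 equiv), 2,6-lutidine, CH2Cl2, −78 → 0 °C
Reagents that add atoms: triethylsilyl trifluoromethanesulfonate, CC[Si](CC)(CC)OS(=O)(=O)C(F)(F)F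
Why: Exhaustive silylation with the reactive silyl triflate protects both the tertiary and the primary hydroxyl.

Step 12
Reactants: 16 (2S,4S)-13-(benzyloxy)-2,4-dimethyl-1,2,4-tris(triethylsilyloxy)tridecane
Product: 17 (2S,4S)-13-(benzyloxy)-2,4-dimethyl-2,4-bis(triethylsilyloxy)tridecanal
Conditions: (COCl)2, DMSO, CH2Cl2, −78 → −30 °C; then Et3N, −78 °C → rt
Reagents that add atoms: none
Why: Under Swern conditions a primary TES ether is activated and oxidised directly to the aldehyde while tertiary TES ethers are inert, and the product has no α-hydrogen so it cannot epimerise.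

Step 13
Reactants: 17 (2S,4S)-13-(benzyloxy)-2,4-dimethyl-2,4-bis(triethylsilyloxy)tridecanal; 18 ethyl acetate
Product: 20 ethyl (3RS,4S,6S)-15-(benzyloxy)-3-hydroxy-4,6-dimethyl-4,6-bis(triethylsilyloxy)pentadecanoate, via lithium enolate 19 (not isolated)
Conditions: LDA, 18, THF, −78 °C; then 17, −78 °C; sat. NH4Cl quench at −78 °C
Reagents that add atoms: none
Why: Intermolecular aldol addition of a preformed lithium ester enolate to a non-enolisable aldehyde forms the C4–C5 bond; the new carbinol centre forms as a mixture (Felkin isomer major) and is erased in step 15.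

Step 14
Reactants: 20 ethyl (3RS,4S,6S)-15-(benzyloxy)-3-hydroxy-4,6-dimethyl-4,6-bis(triethylsilyloxy)pentadecanoate
Product: 22 (4RS,5S)-5-[(2S)-11-(benzyloxy)-2-hydroxy-2-methylundecyl]-4-hydroxy-5-methyloxolan-2-one, via trihydroxy ester 21 (not isolated)
Conditions: 1 M aq. HCl, THF, rt
Reagents that add atoms: none
Why: Acidic hydrolysis of both TES ethers is followed by spontaneous five-membered lactonisation of the γ-hydroxy ester through the tertiary C1 hydroxyl, closing the lactone ring.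

Step 15
Reactants: 22 (4RS,5S)-5-[(2S)-11-(benzyloxy)-2-hydroxy-2-methylundecyl]-4-hydroxy-5-methyloxolan-2-one
Product: 25 (1S,5S,7S)-7-[9-(benzyloxy)nonyl]-1,7-dimethyl-2,6-dioxabicyclo[3.3.0]octan-3-one, via mesylate 23 (not isolated), via butenolide 24 (not isolated)
Conditions: MsCl (1.2 equiv), Et3N, CH2Cl2, −20 → 0 °C; then DBU, rt
Reagents that add atoms: none
Why: Mesylation of the only secondary hydroxyl, E1cB elimination to the butenolide and 5-exo intramolecular oxa-Michael addition of the C7 tertiary alcohol close the tetrahydrofuran; a 5/5 system can only be cis-fused, so C5 is set by C1.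

Step 16
Reactants: 25 (1S,5S,7S)-7-[9-(benzyloxy)nonyl]-1,7-dimethyl-2,6-dioxabicyclo[3.3.0]octan-3-one
Product: 26 (1S,5S,7S)-7-(9-hydroxynonyl)-1,7-dimethyl-2,6-dioxabicyclo[3.3.0]octan-3-one
Conditions: H2 (1 atm), 10% Pd/C, EtOAc, rt
Reagents that add atoms: none
Why: Hydrogenolysis removes the benzyl ether and no other reducible group is present.

Step 17
Reactants: 26 (1S,5S,7S)-7-(9-hydroxynonyl)-1,7-dimethyl-2,6-dioxabicyclo[3.3.0]octan-3-one
Product: 27 9-[(1S,5S,7S)-1,7-dimethyl-3-oxo-2,6-dioxabicyclo[3.3.0]octan-7-yl]nonanal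
Conditions: Dess–Martin periodinane, CH2Cl2, rt
Reagents that add atoms: none
Why: Dess–Martin oxidation gives the aldehyde under non-basic conditions that do not disturb the β-alkoxy lactone.

Step 18
Reactants: 27 9-[(1S,5S,7S)-1,7-dimethyl-3-oxo-2,6-dioxabicyclo[3.3.0]octan-7-yl]nonanal; 28 diethyl cinnamylphosphonate
Product: 30 plakortone P, via lithiated phosphonate 29 (not isolated)
Conditions: 28, LiHMDS, THF, −78 °C; then 27, −78 → 0 °C (any 9Z isomer equilibrated to E with cat. I2, CH2Cl2, light)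
Reagents that add atoms: none
Why: Horner–Wadsworth–Emmons olefination with the allylic phosphonate anion forms the new C9=C10 bond E-selectively while the cinnamyl E-alkene is carried in unchanged, and the aldehyde reacts at −78 °C far faster than the lactone.

## Compound list

1 | (R)-(−)-linalool, (3R)-3,7-dimethylocta-1,6-dien-3-ol | C[C@](O)(C=C)CCC=C(C)C | starting material
2 | triethyl{[(3R)-3,7-dimethylocta-1,6-dien-3-yl]oxy}silane | C[C@](O[Si](CC)(CC)CC)(C=C)CCC=C(C)C | intermediate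
3 | 9-[(3S)-3,7-dimethyl-3-(triethylsilyloxy)oct-6-en-1-yl]-9-borabicyclo[3.3.1]nonane | C[C@](O[Si](CC)(CC)CC)(CCB1C2CCCC1CCC2)CCC=C(C)C | intermediate
4 | (3R)-3,7-dimethyl-3-(triethylsilyloxy)oct-6-en-1-ol | C[C@](O[Si](CC)(CC)CC)(CCO)CCC=C(C)C | intermediate
5 | (3R)-3,7-dimethyl-3-(triethylsilyloxy)oct-6-en-1-yl 4-methylbenzenesulfonate | C[C@](O[Si](CC)(CC)CC)(CCOS(=O)(=O)c1ccc(C)cc1)CCC=C(C)C | intermediate
6 | 7-bromoheptan-1-ol | OCCCCCCCBr | starting material
7 | benzyl 7-bromoheptyl ether | BrCCCCCCCOCc1ccccc1 | intermediate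
8 | [7-(benzyloxy)heptyl]magnesium bromide | Br[Mg]CCCCCCCOCc1ccccc1 | intermediate
9 | {[(6S)-15-(benzyloxy)-2,6-dimethylpentadec-2-en-6-yl]oxy}triethylsilane | C[C@](O[Si](CC)(CC)CC)(CCCCCCCCCOCc1ccccc1)CCC=C(C)C | intermediate
10 | 3-[(3S)-12-(benzyloxy)-3-methyl-3-(triethylsilyloxy)dodecyl]-5,5-dimethyl-1,2,4-trioxolane (ozonide, epimers at the ring CH) | C[C@](O[Si](CC)(CC)CC)(CCCCCCCCCOCc1ccccc1)CCC1OOC(C)(C)O1 | intermediate
11 | (4S)-13-(benzyloxy)-4-methyl-4-(triethylsilyloxy)tridecanal | C[C@](O[Si](CC)(CC)CC)(CCCCCCCCCOCc1ccccc1)CCC=O | intermediate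
12 | (4S)-13-(benzyloxy)-4-methyl-2-methylidene-4-(triethylsilyloxy)tridecanal | C[C@](O[Si](CC)(CC)CC)(CCCCCCCCCOCc1ccccc1)CC(=C)C=O | intermediate
13 | (4S)-13-(benzyloxy)-4-methyl-2-methylidene-4-(triethylsilyloxy)tridecan-1-ol | C[C@](O[Si](CC)(CC)CC)(CCCCCCCCCOCc1ccccc1)CC(=C)CO | intermediate
14 | [(2S)-2-[(2S)-11-(benzyloxy)-2-methyl-2-(triethylsilyloxy)undecyl]oxiran-2-yl]methanol | C[C@](O[Si](CC)(CC)CC)(CCCCCCCCCOCc1ccccc1)C[C@]1(CO)CO1 | intermediate
15 | (2S,4S)-13-(benzyloxy)-2,4-dimethyl-4-(triethylsilyloxy)tridecane-1,2-diol | C[C@](O[Si](CC)(CC)CC)(CCCCCCCCCOCc1ccccc1)C[C@](C)(O)CO | intermediate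
16 | (2S,4S)-13-(benzyloxy)-2,4-dimethyl-1,2,4-tris(triethylsilyloxy)tridecane | C[C@](O[Si](CC)(CC)CC)(CCCCCCCCCOCc1ccccc1)C[C@](C)(O[Si](CC)(CC)CC)CO[Si](CC)(CC)CC | intermediate
17 | (2S,4S)-13-(benzyloxy)-2,4-dimethyl-2,4-bis(triethylsilyloxy)tridecanal | C[C@](O[Si](CC)(CC)CC)(CCCCCCCCCOCc1ccccc1)C[C@](C)(O[Si](CC)(CC)CC)C=O | intermediate
18 | ethyl acetate | CCOC(C)=O | starting material
19 | lithium 1-ethoxyethenolate (lithium enolate of ethyl acetate) | [Li+].[O-]C(=C)OCC | intermediate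
20 | ethyl (3RS,4S,6S)-15-(benzyloxy)-3-hydroxy-4,6-dimethyl-4,6-bis(triethylsilyloxy)pentadecanoate | C[C@](O[Si](CC)(CC)CC)(CCCCCCCCCOCc1ccccc1)C[C@](C)(O[Si](CC)(CC)CC)C(O)CC(=O)OCC | intermediate
21 | ethyl (3RS,4S,6S)-15-(benzyloxy)-3,4,6-trihydroxy-4,6-dimethylpentadecanoate | C[C@](O)(CCCCCCCCCOCc1ccccc1)C[C@](C)(O)C(O)CC(=O)OCC | intermediate
22 | (4RS,5S)-5-[(2S)-11-(benzyloxy)-2-hydroxy-2-methylundecyl]-4-hydroxy-5-methyloxolan-2-one | C[C@](O)(CCCCCCCCCOCc1ccccc1)C[C@]1(C)OC(=O)CC1O | intermediate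
23 | (2S,3RS)-2-[(2S)-11-(benzyloxy)-2-hydroxy-2-methylundecyl]-2-methyl-5-oxooxolan-3-yl methanesulfonate | C[C@](O)(CCCCCCCCCOCc1ccccc1)C[C@]1(C)OC(=O)CC1OS(C)(=O)=O | intermediate
24 | (5S)-5-[(2S)-11-(benzyloxy)-2-hydroxy-2-methylundecyl]-5-methylfuran-2(5H)-one | C[C@](O)(CCCCCCCCCOCc1ccccc1)C[C@]1(C)OC(=O)C=C1 | intermediate
25 | (1S,5S,7S)-7-[9-(benzyloxy)nonyl]-1,7-dimethyl-2,6-dioxabicyclo[3.3.0]octan-3-one | C[C@]1(CCCCCCCCCOCc2ccccc2)C[C@]2(C)OC(=O)C[C@@H]2O1 | intermediate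
26 | (1S,5S,7S)-7-(9-hydroxynonyl)-1,7-dimethyl-2,6-dioxabicyclo[3.3.0]octan-3-one | C[C@]1(CCCCCCCCCO)C[C@]2(C)OC(=O)C[C@@H]2O1 | intermediate
27 | 9-[(1S,5S,7S)-1,7-dimethyl-3-oxo-2,6-dioxabicyclo[3.3.0]octan-7-yl]nonanal | C[C@]1(CCCCCCCCC=O)C[C@]2(C)OC(=O)C[C@@H]2O1 | intermediate
28 | diethyl [(2E)-3-phenylprop-2-en-1-yl]phosphonate (diethyl cinnamylphosphonate) | CCOP(=O)(OCC)C/C=C/c1ccccc1 | starting material
29 | lithium (2E)-1-(diethoxyphosphoryl)-3-phenylprop-2-en-1-ide | [Li+].CCOP(=O)(OCC)[CH-]/C=C/c1ccccc1 | intermediate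
30 | plakortone P, (1S,5S,7S)-1,7-dimethyl-7-[(9E,11E)-12-phenyldodeca-9,11-dien-1-yl]-2,6-dioxabicyclo[3.3.0]octan-3-one | C[C@]1(CCCCCCCC/C=C/C=C/c2ccccc2)C[C@]2(C)OC(=O)C[C@@H]2O1 | target

## Step count and risk

Total step count: 18. Longest linear sequence: 17 steps (1 → 30 through steps 1–3 and 5–18; step 4 prepares the side-chain bromide).

The three steps most likely to fail:

**Step 12 (direct Swern oxidation of the primary TES ether).** The neopentyl-type silyl ether may react sluggishly or the tertiary TES groups may be partly lost. The fallback sets out from diol 15 and comes back at aldehyde 17, reversing the order of oxidation and protection. Parikh–Doering oxidation (SO3·pyridine, DMSO, i-Pr2NEt) touches only the primary alcohol and gives (2S,4S)-13-(benzyloxy)-2-hydroxy-2,4-dimethyl-4-(triethylsilyloxy)tridecanal F1, which cannot enolise. Silylation of its tertiary hydroxyl with TESOTf and 2,6-lutidine then gives 17.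

**Step 15 (mesylation, elimination, oxa-Michael cascade).** Competing sulfonylation of the tertiary C7 hydroxyl or incomplete ring closure would cost material. The fallback sets out from aldol adduct 20 and comes back at 25, closing the rings from an acyclic enoate instead of a butenolide. With both tertiary alcohols still silylated, MsCl and Et3N can only give ethyl (3RS,4S,6S)-15-(benzyloxy)-4,6-dimethyl-3-(methylsulfonyloxy)-4,6-bis(triethylsilyloxy)pentadecanoate F2. DBU eliminates this to ethyl (2E,4S,6S)-15-(benzyloxy)-4,6-dimethyl-4,6-bis(triethylsilyloxy)pentadec-2-enoate F3. TBAF in THF removes both silyl groups to give ethyl (2E,4S,6S)-15-(benzyloxy)-4,6-dihydroxy-4,6-dimethylpentadec-2-enoate F4. Under the basic fluoride conditions its C6 hydroxyl adds 5-exo to the enoate, giving ethyl 2-[(2S,3S,5S)-5-[9-(benzyloxy)nonyl]-3-hydroxy-3,5-dimethyloxolan-2-yl]acetate F5, which lactonises to 25. The trans oxolane isomer reverts by retro-Michael and is funnelled to the same product.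

**Step 18 (HWE olefination).** The E/Z ratio at the new alkene and the base sensitivity of the β-alkoxy lactone are the concerns. The fallback sets out from aldehyde 27 and comes back at target 30, fixing both alkene geometries by reagents instead of by olefination selectivity. Ohira–Bestmann homologation (dimethyl (1-diazo-2-oxopropyl)phosphonate, K2CO3, MeOH, mild acidic work-up to re-close any opened lactone) gives (1S,5S,7S)-7-(dec-9-yn-1-yl)-1,7-dimethyl-2,6-dioxabicyclo[3.3.0]octan-3-one F6. Hydrozirconation with Cp2Zr(H)Cl followed by iodine gives (1S,5S,7S)-7-[(9E)-10-iododec-9-en-1-yl]-1,7-dimethyl-2,6-dioxabicyclo[3.3.0]octan-3-one F7. Suzuki coupling with (E)-2-phenylvinylboronic acid (Pd(PPh3)4, K3PO4, THF/H2O) then gives 30.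

## Further compounds

F1 | step 12 | (2S,4S)-13-(benzyloxy)-2-hydroxy-2,4-dimethyl-4-(triethylsilyloxy)tridecanal | C[C@](O[Si](CC)(CC)CC)(CCCCCCCCCOCc1ccccc1)C[C@](C)(O)C=O
F2 | step 15 | ethyl (3RS,4S,6S)-15-(benzyloxy)-4,6-dimethyl-3-(methylsulfonyloxy)-4,6-bis(triethylsilyloxy)pentadecanoate | C[C@](O[Si](CC)(CC)CC)(CCCCCCCCCOCc1ccccc1)C[C@](C)(O[Si](CC)(CC)CC)C(OS(C)(=O)=O)CC(=O)OCC
F3 | step 15 | ethyl (2E,4S,6S)-15-(benzyloxy)-4,6-dimethyl-4,6-bis(triethylsilyloxy)pentadec-2-enoate | C[C@](O[Si](CC)(CC)CC)(CCCCCCCCCOCc1ccccc1)C[C@](C)(O[Si](CC)(CC)CC)/C=C/C(=O)OCC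
F4 | step 15 | ethyl (2E,4S,6S)-15-(benzyloxy)-4,6-dihydroxy-4,6-dimethylpentadec-2-enoate | C[C@](O)(CCCCCCCCCOCc1ccccc1)C[C@](C)(O)/C=C/C(=O)OCC
F5 | step 15 | ethyl 2-[(2S,3S,5S)-5-[9-(benzyloxy)nonyl]-3-hydroxy-3,5-dimethyloxolan-2-yl]acetate | C[C@]1(CCCCCCCCCOCc2ccccc2)C[C@](C)(O)[C@H](CC(=O)OCC)O1
F6 | step 18 | (1S,5S,7S)-7-(dec-9-yn-1-yl)-1,7-dimethyl-2,6-dioxabicyclo[3.3.0]octan-3-one | C[C@]1(CCCCCCCCC#C)C[C@]2(C)OC(=O)C[C@@H]2O1
F7 | step 18 | (1S,5S,7S)-7-[(9E)-10-iododec-9-en-1-yl]-1,7-dimethyl-2,6-dioxabicyclo[3.3.0]octan-3-one | C[C@]1(CCCCCCCC/C=C/I)C[C@]2(C)OC(=O)C[C@@H]2O1
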